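**Retrosynthetic overview**

1. Target 12 comes from flavanone 10 by BCl3 cleavage of the ring D benzyl ether and the C5 methyl ether; 10 comes from the cis-flavan-4-ol 11 by oxidation at C4.
2. 11 comes from flavone 9 by enantioselective hydrogenation. C2 is the only stereocentre, and its O1–C2 bond in ring C lies β to the C4 carbonyl and can open by retro-oxa-Michael reaction; the whole skeleton is therefore carried as the planar flavone with a C2=C3 double bond and C2 is set last.
3. 9 comes from the 1,3-diketone 8 by cyclodehydration (closes ring C); 8 comes from acetophenone 6 and benzoyl chloride 7 by C-acylation of the enolate.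
4. 6 comes from 2'-hydroxy-4',5',6'-trimethoxyacetophenone 2 and benzyl alcohol 5 by Friedel–Crafts benzylation at the only free CH of ring A (the future C8); 2 is made from phenol 1 and 5 from aldehyde 3.
5. Ring order: rings A, B and D are bought; ring C is the only ring formed (step 6).

Key step: step 7

Assumption: the (R,R) imidazolinium salt is taken to deliver hydrogen to the face of C2 that gives 2S; the sense of induction is to be checked on the parent flavone, and the (S,S) salt is used if it proves opposite.

**Route**

Step 1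
Reactants: 1 3,4,5-trimethoxyphenol
Product: 2 2'-hydroxy-4',5',6'-trimethoxyacetophenone
Conditions: AcOH, BF3·OEt2 (3 equiv), 90 °C; then H2O
Reagents that add atoms: acetic acid, CC(=O)O
Why: BF3-mediated ortho C-acetylation of an electron-rich phenol (Friedel–Crafts acylation/Fries manifold), in which the two ortho positions are equivalent, the para position is blocked, and the difluoroboron chelate of the o-hydroxy ketone shuts down a second acylation.

Step 2
Reactants: 3 2-hydroxy-5-methoxybenzaldehyde
Product: 4 2-(benzyloxy)-5-methoxybenzaldehyde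
Conditions: BnBr (1.1 equiv), K2CO3 (1.5 equiv), DMF, 60 °C
Reagents that add atoms: benzyl bromide, BrCc1ccccc1
Why: Williamson ether synthesis on the only phenol present, which masks the ring D hydroxyl through the acidic and strongly basic steps that follow.

Step 3
Reactants: 4 2-(benzyloxy)-5-methoxybenzaldehyde
Product: 5 [2-(benzyloxy)-5-methoxyphenyl]methanol
Conditions: NaBH4, MeOH, 0 °C
Reagents that add atoms: none
Why: Borohydride reduction of an aryl aldehyde to the benzylic alcohol, which leaves the ethers untouched.

Step 4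
Reactants: 2 2'-hydroxy-4',5',6'-trimethoxyacetophenone (1.5 equiv); 5 [2-(benzyloxy)-5-methoxyphenyl]methanol (added slowly)
Product: 6 3'-[2-(benzyloxy)-5-methoxybenzyl]-2'-hydroxy-4',5',6'-trimethoxyacetophenone
Conditions: p-TsOH·H2O (10 mol%), HFIP/CH2Cl2 (1:1), 25–40 °C
Reagents that add atoms: none
Why: Dehydrative Friedel–Crafts benzylation in which the benzylic cation, stabilised by its ortho benzyloxy group, is taken up by C3' of 2, the single unsubstituted ring A carbon (ortho to the hydroxyl and para to the 6'-methoxy group), so that neither regioisomers nor double benzylation are possible.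

Step 5
Reactants: 6 3'-[2-(benzyloxy)-5-methoxybenzyl]-2'-hydroxy-4',5',6'-trimethoxyacetophenone; 7 benzoyl chloride (1.05 equiv)
Product: 8 1-{3-[2-(benzyloxy)-5-methoxybenzyl]-2-hydroxy-4,5,6-trimethoxyphenyl}-3-phenylpropane-1,3-dione
Conditions: LiN(SiMe3)2 (3.2 equiv), THF, −78 to −10 °C; then 7, −78 °C to rt; aq. HCl
Reagents that add atoms: none
Why: Claisen-type C-benzoylation of the lithium enolate of the phenoxide–enolate dianion (the direct, base-mediated form of the Baker–Venkataraman route to o-hydroxydibenzoylmethanes), with the third equivalent of amide absorbing the acidity of the diketone so that it is not acylated again.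

Step 6
Reactants: 8 1-{3-[2-(benzyloxy)-5-methoxybenzyl]-2-hydroxy-4,5,6-trimethoxyphenyl}-3-phenylpropane-1,3-dione
Product: 9 8-[2-(benzyloxy)-5-methoxybenzyl]-5,6,7-trimethoxyflavone
Conditions: p-TsOH·H2O (0.2 equiv), toluene, 90 °C, Dean–Stark
Reagents that add atoms: none
Why: Acid-catalysed cyclodehydration of an o-hydroxyaryl 1,3-diketone (the closing stage of the Baker–Venkataraman flavone synthesis), in which the phenol oxygen adds to the benzoyl carbonyl and water is lost to form the 4-pyranone ring C under acid mild enough to keep the benzyl ether.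

Step 7
Reactants: 9 8-[2-(benzyloxy)-5-methoxybenzyl]-5,6,7-trimethoxyflavone
Product: 11 (2S,4S)-8-[2-(benzyloxy)-5-methoxybenzyl]-5,6,7-trimethoxyflavan-4-ol, via protected (2S)-flavanone 10 (not isolated)
Conditions: [Ru(cod)(2-methylallyl)2] (5 mol%), (R,R)-1,3-bis[1-(1-naphthyl)ethyl]-4,5-dihydroimidazolium tetrafluoroborate (10 mol%), KOt-Bu (15 mol%), n-hexane, 70 °C (catalyst formation); then 9, toluene, H2 (100 bar), 25–40 °C
Reagents that add atoms: none
Why: Asymmetric hydrogenation of a flavone on a chiral ruthenium bis(N-heterocyclic carbene) catalyst (divalent ruthenium), a known reaction type for flavones and chromones applied here to a ring A that carries no hydrogen: the ruthenium hydride adds hydrogen across the polarised C2=C3 bond of the vinylogous ester to give flavanone 10, whose C4 ketone is then reduced in the same flask. No ring is closed and no skeletal bond is formed. C2 is set by catalyst control, the two 1-(1-naphthyl)ethyl-substituted carbene ligands choosing the enantioface that receives hydride (2S with the ligand enantiomer assumed above), and C4 is set by hydride delivery to the carbonyl face anti to the C2 phenyl group, which gives the 2,4-cis alcohol; C4 is sacrificial because step 8 oxidises it away. The step needs chemoselectivity for the pyranone over the three benzene rings and the benzyl ether, which the conjugated, electron-poor C2=C3–C4=O unit should secure at ambient temperature, and the follow-up reduction of the ketone removes the carbonyl through which residual tert-butoxide could racemise C2 by retro-oxa-Michael opening. The C8 benzyl group and the C5 methoxy group lie away from C2, so enantioface discrimination should resemble that of simple flavones, and any 10 that escapes carbonyl reduction next to the peri methoxy group converges in step 8.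

Step 8
Reactants: 11 (2S,4S)-8-[2-(benzyloxy)-5-methoxybenzyl]-5,6,7-trimethoxyflavan-4-ol
Product: 10 (2S)-8-[2-(benzyloxy)-5-methoxybenzyl]-5,6,7-trimethoxyflavanone
Conditions: Dess–Martin periodinane (1.3 equiv), CH2Cl2, 0 °C to rt
Reagents that add atoms: none
Why: Dess–Martin oxidation of the secondary benzylic alcohol under near-neutral, base-free conditions returns the C4 ketone without touching C2, and the C4 configuration of the alcohol is irrelevant.

Step 9
Reactants: 10 (2S)-8-[2-(benzyloxy)-5-methoxybenzyl]-5,6,7-trimethoxyflavanone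
Product: 12 (2S)-5-hydroxy-8-(2-hydroxy-5-methoxybenzyl)-6,7-dimethoxyflavanone
Conditions: BCl3 (4 equiv), pentamethylbenzene (3 equiv), CH2Cl2, −78 to 0 °C; then H2O
Reagents that add atoms: none
Why: Lewis-acid ether cleavage in which BCl3 removes the aryl benzyl ether (the benzyl cation being trapped by pentamethylbenzene) and, through a six-membered boron chelate with the C4 carbonyl, only the peri C5 methyl ether, while the low temperature spares the C6, C7 and ring D methyl ethers and the O1–C2 bond.

**Compound list**

1 | 3,4,5-trimethoxyphenol | COc1cc(O)cc(OC)c1OC | starting material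
2 | 2'-hydroxy-4',5',6'-trimethoxyacetophenone | CC(=O)c1c(O)cc(OC)c(OC)c1OC | intermediate
3 | 2-hydroxy-5-methoxybenzaldehyde | COc1ccc(O)c(C=O)c1 | starting material
4 | 2-(benzyloxy)-5-methoxybenzaldehyde | COc1ccc(OCc2ccccc2)c(C=O)c1 | intermediate
5 | [2-(benzyloxy)-5-methoxyphenyl]methanol | COc1ccc(OCc2ccccc2)c(CO)c1 | intermediate
6 | 3'-[2-(benzyloxy)-5-methoxybenzyl]-2'-hydroxy-4',5',6'-trimethoxyacetophenone | CC(=O)c1c(O)c(Cc2cc(OC)ccc2OCc2ccccc2)c(OC)c(OC)c1OC | intermediate
7 | benzoyl chloride | O=C(Cl)c1ccccc1 | starting material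
8 | 1-{3-[2-(benzyloxy)-5-methoxybenzyl]-2-hydroxy-4,5,6-trimethoxyphenyl}-3-phenylpropane-1,3-dione | O=C(CC(=O)c1ccccc1)c1c(O)c(Cc2cc(OC)ccc2OCc2ccccc2)c(OC)c(OC)c1OC | intermediate
9 | 8-[2-(benzyloxy)-5-methoxybenzyl]-5,6,7-trimethoxyflavone | COc1ccc(OCc2ccccc2)c(Cc2c(OC)c(OC)c(OC)c3c2OC(c2ccccc2)=CC3=O)c1 | intermediate
10 | (2S)-8-[2-(benzyloxy)-5-methoxybenzyl]-5,6,7-trimethoxyflavanone | COc1ccc(OCc2ccccc2)c(Cc2c(OC)c(OC)c(OC)c3c2O[C@H](c2ccccc2)CC3=O)c1 | intermediate
11 | (2S,4S)-8-[2-(benzyloxy)-5-methoxybenzyl]-5,6,7-trimethoxyflavan-4-ol (2,4-cis) | COc1ccc(OCc2ccccc2)c(Cc2c(OC)c(OC)c(OC)c3c2O[C@H](c2ccccc2)C[C@@H]3O)c1 | intermediate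
12 | (2S)-5-hydroxy-8-(2-hydroxy-5-methoxybenzyl)-6,7-dimethoxyflavanone | COc1ccc(O)c(Cc2c(OC)c(OC)c(O)c3c2O[C@H](c2ccccc2)CC3=O)c1 | target

**Step count and risks**

Total step count: 9. Longest linear sequence: 8 steps (3 → 4 → 5 → 6 → 8 → 9 → 11 → 10 → 12).

Steps most likely to fail:

Step 7. The electron-rich, fully substituted ring A may slow hydrogen uptake at the vinylogous ester. Enantioface discrimination may fall short on this untested substitution pattern, or a benzene ring may be reduced in competition. The fallback sets C2 by carbon–carbon bond formation and starts from 6. Condensation of 6 with N,N-dimethylformamide dimethyl acetal (toluene, 100 °C) would give (E)-1-{3-[2-(benzyloxy)-5-methoxybenzyl]-2-hydroxy-4,5,6-trimethoxyphenyl}-3-(dimethylamino)prop-2-en-1-one F1. Dilute HCl in CH2Cl2 would close it, with loss of dimethylamine, to 8-[2-(benzyloxy)-5-methoxybenzyl]-5,6,7-trimethoxy-4H-chromen-4-one F2. Asymmetric conjugate addition of phenylboronic acid to F2 would follow, with Pd(OCOCF3)2 (divalent palladium), 4-tert-butyl-2-(pyridin-2-yl)-4,5-dihydrooxazole (enantiomer chosen for 2S), NH4PF6 and water in 1,2-dichloroethane at 60 °C. This is a known route from chromones to flavanones and would come back to the route at 10, which then goes into step 9; steps 5 to 8 are bypassed.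

Step 4. The benzylic cation may alkylate the electron-rich ring D of another molecule of 5 faster than the acyl-deactivated ring A of 2, which would lead to oligomers, or the acid may remove the benzyl ether. The fallback forms the same bond through a neutral ortho-quinone methide and starts from 3 and 2. Reduction of 3 with NaBH4 in MeOH would give 2-(hydroxymethyl)-4-methoxyphenol F3. Heating F3 with 2 in xylene at 140 °C without acid would dehydrate it to the ortho-quinone methide, which C3' of 2 attacks to give 2'-hydroxy-3'-(2-hydroxy-5-methoxybenzyl)-4',5',6'-trimethoxyacetophenone F4. Benzylation with BnBr and K2CO3 in acetone would take place on the ring D phenol only, the 2'-hydroxyl being held in a hydrogen bond to the acetyl carbonyl and flanked on both sides, and would come back to the route at 6.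

Step 9. The Lewis acid may open the O1–C2 bond of the chelated flavanone (retro-oxa-Michael reaction and reclosure), which would erode the configuration at C2, or the ether cleavage may run on to the C6 methoxy group. The fallback moves the Lewis-acid chemistry in front of the stereocentre and starts from 9. Treatment of 9 with BCl3 and pentamethylbenzene (CH2Cl2, −78 to 0 °C) would give 5-hydroxy-8-(2-hydroxy-5-methoxybenzyl)-6,7-dimethoxyflavone F5, where no stereocentre can be lost. Benzylation of both hydroxyls (BnBr, K2CO3, DMF, 60 °C) would give 5-(benzyloxy)-8-[2-(benzyloxy)-5-methoxybenzyl]-6,7-dimethoxyflavone F6. Hydrogenation under the conditions of step 7 would give (2S,4S)-5-(benzyloxy)-8-[2-(benzyloxy)-5-methoxybenzyl]-6,7-dimethoxyflavan-4-ol F7. Dess–Martin oxidation would give (2S)-5-(benzyloxy)-8-[2-(benzyloxy)-5-methoxybenzyl]-6,7-dimethoxyflavanone F8. Neutral hydrogenolysis (H2, 1 bar, Pd/C, EtOAc, rt) would remove both benzyl groups and come back to the route at 12.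

**Further compounds**

F1 | step 7 | (E)-1-{3-[2-(benzyloxy)-5-methoxybenzyl]-2-hydroxy-4,5,6-trimethoxyphenyl}-3-(dimethylamino)prop-2-en-1-one | CN(C)/C=C/C(=O)c1c(O)c(Cc2cc(OC)ccc2OCc2ccccc2)c(OC)c(OC)c1OC
F2 | step 7 | 8-[2-(benzyloxy)-5-methoxybenzyl]-5,6,7-trimethoxy-4H-chromen-4-one | COc1ccc(OCc2ccccc2)c(Cc2c(OC)c(OC)c(OC)c3c2OC=CC3=O)c1
F3 | step 4 | 2-(hydroxymethyl)-4-methoxyphenol | COc1ccc(O)c(CO)c1
F4 | step 4 | 2'-hydroxy-3'-(2-hydroxy-5-methoxybenzyl)-4',5',6'-trimethoxyacetophenone | CC(=O)c1c(O)c(Cc2cc(OC)ccc2O)c(OC)c(OC)c1OC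
F5 | step 9 | 5-hydroxy-8-(2-hydroxy-5-methoxybenzyl)-6,7-dimethoxyflavone | COc1ccc(O)c(Cc2c(OC)c(OC)c(O)c3c2OC(c2ccccc2)=CC3=O)c1
F6 | step 9 | 5-(benzyloxy)-8-[2-(benzyloxy)-5-methoxybenzyl]-6,7-dimethoxyflavone | COc1ccc(OCc2ccccc2)c(Cc2c(OC)c(OC)c(OCc3ccccc3)c3c2OC(c2ccccc2)=CC3=O)c1
F7 | step 9 | (2S,4S)-5-(benzyloxy)-8-[2-(benzyloxy)-5-methoxybenzyl]-6,7-dimethoxyflavan-4-ol | COc1ccc(OCc2ccccc2)c(Cc2c(OC)c(OC)c(OCc3ccccc3)c3c2O[C@H](c2ccccc2)C[C@@H]3O)c1
F8 | step 9 | (2S)-5-(benzyloxy)-8-[2-(benzyloxy)-5-methoxybenzyl]-6,7-dimethoxyflavanone | COc1ccc(OCc2ccccc2)c(Cc2c(OC)c(OC)c(OCc3ccccc3)c3c2O[C@H](c2ccccc2)CC3=O)c1
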